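**Retrosynthetic overview**

- The target is (8R)-polypoda-13E,17E,21-triene-3β,8α-diol: a trans-decalin (ring A = C1–C5 and C10, ring B = C5–C10) with a homofarnesyl chain on C9.
- The strategy rests on C4, the quaternary gem-dimethyl carbon of ring A that lies between the C3 carbinol and the C5 ring-fusion CH. C4 with its two methyls is the isopropenyl group of (R)-carvone; the carvone ring and its methyl are C5–C10 of ring B and the C8 methyl.
- Disconnections, backwards: C11–C12 (C11 α-sulfonyl carbanion + (2E,6E)-farnesyl bromide); C9–C11 (methoxycarbonylation of a C9 enol triflate), with 8α-OH/9α-H from an 8α,9α-epoxy ester; C3–C4 (hydrogen-atom-transfer radical closure of ring A onto a C3 aldehyde); C10–C1 and C10–CH3 (two enolate alkylations of carvone).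
- Ring order: ring B is the carvone ring from the start, ring A is closed in step 5, and the side chain is attached last.

Key step: step 5

Remark on the chemistry: decalin positions follow drimane/labdane numbering (C11 is the carbon on C9, α is the face opposite the C10 methyl); carvone C1, C2, C3, C4, C5, C6 become C9, C8, C7, C6, C5, C10.

**Route**

Step 1
Reactants: 1 (R)-(−)-carvone
Product: 3 (5R)-2,6-dimethyl-5-(prop-1-en-2-yl)cyclohex-2-en-1-one (6-methylcarvone as a C6 epimer mixture), via carvone lithium α′-enolate 2 (not isolated)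
Conditions: LiN(i-Pr)2, THF, −78 °C; then MeI, −78 → 0 °C
Reagents that add atoms: iodomethane, CI; lithium diisopropylamide, [Li]N(C(C)C)C(C)C (the lithium of 2 only)
Why: Kinetic deprotonation at the α′ CH2 (carvone C6, the future C10) gives the cross-conjugated enolate, and enolate C-alkylation with MeI installs the future C10 methyl; the new centre forms as an epimer mixture that is erased by enolisation in step 2.

Step 2
Reactants: 3 6-methylcarvone (C6 epimer mixture); 4 allyl bromide
Product: 6 6-allyl-2,6-dimethyl-5-(prop-1-en-2-yl)cyclohex-2-en-1-one (allyl trans to isopropenyl), via 6-methylcarvone lithium enolate 5 (not isolated)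
Conditions: LiN(i-Pr)2, THF, −78 → −10 °C; then 4, DMPU, −78 °C → rt
Reagents that add atoms: lithium diisopropylamide, [Li]N(C(C)C)C(C)C (the lithium of 5 only)
Why: Enolate alkylation: allyl bromide attacks the tetrasubstituted cross-conjugated enolate on the face anti to the neighbouring isopropenyl group, which sets the quaternary centre (future C10) with allyl trans and methyl cis to isopropenyl, the relationship that becomes the trans ring fusion (5α-H, 10β-CH3).

Step 3
Reactants: 6 6-allyl-2,6-dimethyl-5-(prop-1-en-2-yl)cyclohex-2-en-1-one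
Product: 8 6-(3-hydroxypropyl)-2,6-dimethyl-5-(prop-1-en-2-yl)cyclohex-2-en-1-one (hydroxypropyl trans to isopropenyl), via alkylbis(3-methylbutan-2-yl)borane 7 (not isolated)
Conditions: disiamylborane (from BH3·THF and 2-methylbut-2-ene), THF, 0 °C; then NaBO3·4H2O, H2O, 0 °C → rt
Reagents that add atoms: disiamylborane, CC(C)C(C)BC(C)C(C)C (boron and alkyl groups of 7 only); sodium perborate, B(=O)O[O-].[Na+] (the hydroxyl oxygen of 8)
Why: Anti-Markovnikov hydroboration–oxidation: the bulky dialkylborane should add boron to the terminal carbon of the monosubstituted allyl alkene much faster than it reacts with the 1,1-disubstituted isopropenyl group, the trisubstituted enone C=C or the hindered carbonyl, and perborate oxidises the C–B bond under conditions mild enough to leave the enone; no stereocentre is formed.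

Step 4
Reactants: 8 6-(3-hydroxypropyl)-2,6-dimethyl-5-(prop-1-en-2-yl)cyclohex-2-en-1-one
Product: 9 3-[1,3-dimethyl-2-oxo-6-(prop-1-en-2-yl)cyclohex-3-en-1-yl]propanal (propanal chain trans to isopropenyl)
Conditions: Dess–Martin periodinane, NaHCO3, CH2Cl2, 0 °C → rt
Reagents that add atoms: none
Why: Dess–Martin oxidation of the primary alcohol to the aldehyde under buffered, neutral conditions that leave the alkenes and the enone untouched and create no stereocentre.

Step 5
Reactants: 9 3-[1,3-dimethyl-2-oxo-6-(prop-1-en-2-yl)cyclohex-3-en-1-yl]propanal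
Product: 10 3β-hydroxy-11-nordrim-7-en-9-one (trans-decalin with 5α-H and 10β-CH3)
Conditions: Fe(acac)3 (0.5 equiv), PhSiH3 (slow addition), degassed EtOH/(CH2OH)2, high dilution, 50 °C
Reagents that add atoms: none
Why: Fe(acac)3 and PhSiH3 in ethanol generate an iron hydride that transfers a hydrogen atom to the CH2 terminus of the isopropenyl group, giving the tertiary C4 radical with both methyls in place; this radical adds to the aldehyde carbon C3, and the alkoxy radical is reduced and protonated to the C3 carbinol. The closest known reaction type is the iron-hydride hydrogen-atom-transfer reductive cyclization of alkene-tethered ketones, of which the aldehyde acceptor is a direct extension, in line with the long-established 6-exo additions of alkyl radicals to aldehydes. Ring A closes in 6-exo-trig mode onto the carbonyl carbon (C3–C4 bond); attack at the aldehyde oxygen would need a seven-membered ring and closure onto the enone or the C9 carbonyl a four-membered one, so no other ring size competes. The only new stereocentre is C3: in the chair transition state the C10 methyl is axial and the carbonyl oxygen sits pseudo-equatorial, away from the axial 1α and 5α hydrogens, and because addition to C=O is reversible the more stable equatorial (3β) alkoxy radical should be the one drained by reduction; C5 and C10 are already fixed trans by step 2. The step needs hydrogen-atom transfer to the isopropenyl group in preference to the enone, which the electron-rich 1,1-disubstituted alkene secures over the electron-poor trisubstituted enone C=C, and it needs ring closure to outrun simple reduction of the radical, which dilution and slow silane addition favour.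

Step 6
Reactants: 10 3β-hydroxy-11-nordrim-7-en-9-one
Product: 11 3β-(tert-butyldimethylsilyloxy)-11-nordrim-7-en-9-one
Conditions: TBSCl, imidazole, DMAP (cat.), DMF, 40 °C
Reagents that add atoms: tert-butyldimethylsilyl chloride, CC(C)(C)[Si](C)(C)Cl
Why: Imidazole-promoted silylation of the equatorial 3β-hydroxyl masks the alcohol for the hydride, enolate and carbanion steps that follow; no stereocentre changes.

Step 7
Reactants: 11 3β-(tert-butyldimethylsilyloxy)-11-nordrim-7-en-9-one
Product: 13 3β-(tert-butyldimethylsilyloxy)-11-nordrim-8-en-9-yl trifluoromethanesulfonate, via lithium 8-en-9-olate 12 (not isolated)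
Conditions: LiBH(s-Bu)3, THF, −78 °C; then PhNTf2, −78 °C → rt
Reagents that add atoms: N-phenylbis(trifluoromethanesulfonimide), O=S(=O)(N(c1ccccc1)S(=O)(=O)C(F)(F)F)C(F)(F)F; lithium tri-sec-butylborohydride, [Li+].CCC(C)[BH-](C(C)CC)C(C)CC (the lithium of 12 only)
Why: Conjugate (1,4) hydride reduction of the α-methyl enone by the bulky borohydride, the carbonyl being shielded by the quaternary C10, gives the C8=C9 enolate regiospecifically, and O-sulfonylation with PhNTf2 traps it as the enol triflate; C8 stays sp2, so no stereocentre is set.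

Step 8
Reactants: 13 3β-(tert-butyldimethylsilyloxy)-11-nordrim-8-en-9-yl trifluoromethanesulfonate
Product: 14 methyl 3β-(tert-butyldimethylsilyloxy)drim-8-en-11-oate
Conditions: CO (1 atm), Pd(OAc)2 (cat.), PPh3, Et3N, MeOH/DMF, 65 °C
Reagents that add atoms: carbon monoxide, [C-]#[O+]; methanol, CO
Why: Palladium-catalysed alkoxycarbonylation of the enol triflate (oxidative addition, CO insertion, methanolysis of the acylpalladium) installs C11 on C9 as the methyl ester; no stereocentre is formed.

Step 9
Reactants: 14 methyl 3β-(tert-butyldimethylsilyloxy)drim-8-en-11-oate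
Product: 15 methyl 8α,9α-epoxy-3β-(tert-butyldimethylsilyloxy)driman-11-oate
Conditions: mCPBA, NaHCO3, CH2Cl2, 0 °C → rt
Reagents that add atoms: 3-chloroperoxybenzoic acid, OOC(=O)c1cccc(Cl)c1
Why: Prilezhaev epoxidation of the tetrasubstituted C8=C9 alkene, whose ester is twisted out of conjugation by the flanking C10 quaternary carbon and C8 methyl so that the alkene stays nucleophilic; the peracid should approach the α face, away from the axial C10 methyl, which sets the C8 oxygen α (C8 methyl β) and the C9 oxygen α.

Step 10
Reactants: 15 methyl 8α,9α-epoxy-3β-(tert-butyldimethylsilyloxy)driman-11-oate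
Product: 16 methyl 3β-(tert-butyldimethylsilyloxy)-8α-hydroxydriman-11-oate (9α-H)
Conditions: SmI2, HMPA, MeOH, THF, −78 → 0 °C
Reagents that add atoms: none
Why: Reductive opening of the α,β-epoxy ester by two single-electron transfers from SmI2 breaks the C9–O bond (α to the ester) and keeps the 8α-hydroxyl; the samarium enolate should be protonated on its open α face, the β face being covered by the axial C10 and C8 methyls, which sets 9α-H with the ester equatorial, also the more stable arrangement.

Step 11
Reactants: 16 methyl 3β-(tert-butyldimethylsilyloxy)-8α-hydroxydriman-11-oate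
Product: 17 3β-(tert-butyldimethylsilyloxy)drimane-8α,11-diol
Conditions: LiAlH4, THF, 0 °C
Reagents that add atoms: none
Why: Hydride reduction of the ester to the primary alcohol with LiAlH4; the C8 alkoxide forms first, and C9 is not epimerised under these non-equilibrating conditions.

Step 12
Reactants: 17 3β-(tert-butyldimethylsilyloxy)drimane-8α,11-diol
Product: 18 3β-(tert-butyldimethylsilyloxy)-11-(phenylsulfanyl)driman-8α-ol
Conditions: PhSSPh, n-Bu3P, pyridine, rt → 50 °C
Reagents that add atoms: diphenyl disulfide, c1ccccc1SSc1ccccc1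
Why: Hata reaction: n-Bu3P and PhSSPh turn the primary C11 hydroxyl into an alkoxyphosphonium ion that thiolate displaces by SN2, while the tertiary C8 hydroxyl cannot be displaced; no stereocentre is touched.

Step 13
Reactants: 18 3β-(tert-butyldimethylsilyloxy)-11-(phenylsulfanyl)driman-8α-ol
Product: 19 3β-(tert-butyldimethylsilyloxy)-11-(phenylsulfonyl)driman-8α-ol
Conditions: mCPBA (2.2 equiv), NaHCO3, CH2Cl2, 0 °C
Reagents that add atoms: 3-chloroperoxybenzoic acid, OOC(=O)c1cccc(Cl)c1
Why: Oxidation of the sulfide to the sulfone with two equivalents of peracid; the molecule holds no alkene at this stage, and the silyl ether and tertiary alcohol are inert.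

Step 14
Reactants: 19 3β-(tert-butyldimethylsilyloxy)-11-(phenylsulfonyl)driman-8α-ol; 20 (2E,6E)-farnesyl bromide
Product: 22 3β-(tert-butyldimethylsilyloxy)-11-(phenylsulfonyl)polypoda-13E,17E,21-trien-8α-ol (C11 epimer mixture), via C11,O8-dilithio sulfone 21 (not isolated)
Conditions: n-BuLi (2.1 equiv), THF/DMPU, −78 → −20 °C; then 20, −78 → 0 °C
Reagents that add atoms: n-butyllithium, [Li]CCCC (the lithium atoms of 21 only)
Why: Alkylation of an α-sulfonyl carbanion (Julia-type coupling): the second equivalent of n-BuLi deprotonates C11 after the C8 hydroxyl, and the carbanion should displace bromide from 20 by SN2 at the primary allylic carbon with the E alkenes unchanged; the new C11 centre forms as an epimer mixture that is removed in step 15.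

Step 15
Reactants: 22 3β-(tert-butyldimethylsilyloxy)-11-(phenylsulfonyl)polypoda-13E,17E,21-trien-8α-ol
Product: 23 3β-(tert-butyldimethylsilyloxy)polypoda-13E,17E,21-trien-8α-ol
Conditions: Na(Hg), Na2HPO4, MeOH/THF, −20 → 0 °C
Reagents that add atoms: none
Why: Reductive desulfonylation by electron transfer from sodium amalgam cleaves the C11–S bond and protonates C11 in buffered methanol; the sulfone is homoallylic, so the trisubstituted alkenes should neither migrate nor isomerise.

Step 16
Reactants: 23 3β-(tert-butyldimethylsilyloxy)polypoda-13E,17E,21-trien-8α-ol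
Product: 24 (8R)-polypoda-13E,17E,21-triene-3β,8α-diol (CID57401582)
Conditions: Bu4NF, THF, 50 °C
Reagents that add atoms: none
Why: Fluoride-mediated cleavage of the silyl ether frees the 3β-hydroxyl under basic conditions that spare the tertiary alcohol and the polyene; warming is planned because the ether sits next to the C4 quaternary carbon.

**Compound list**

1 | (R)-(−)-carvone | CC1=CC[C@@H](C(C)=C)CC1=O | starting material
2 | lithium α′-enolate of carvone (O–Li on C1; C1=C6 and C2=C3) | CC1=CC[C@@H](C(C)=C)C=C1O[Li] | intermediate (not isolated)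
3 | (5R)-2,6-dimethyl-5-(prop-1-en-2-yl)cyclohex-2-en-1-one, C6 epimer mixture | CC1=CC[C@@H](C(C)=C)C(C)C1=O | intermediate
4 | allyl bromide | C=CCBr | starting material
5 | lithium enolate of 3 (O–Li on C1; C1=C6 and C2=C3) | CC1=CC[C@@H](C(C)=C)C(C)=C1O[Li] | intermediate (not isolated)
6 | 6-allyl-2,6-dimethyl-5-(prop-1-en-2-yl)cyclohex-2-en-1-one, allyl trans to isopropenyl, C5 as in (R)-carvone | CC1=CC[C@@H](C(C)=C)[C@](C)(CC=C)C1=O | intermediate
7 | {3-[1,3-dimethyl-2-oxo-6-(prop-1-en-2-yl)cyclohex-3-en-1-yl]propyl}bis(3-methylbutan-2-yl)borane | CC1=CC[C@@H](C(C)=C)[C@](C)(CCCB(C(C)C(C)C)C(C)C(C)C)C1=O | intermediate (not isolated)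
8 | 6-(3-hydroxypropyl)-2,6-dimethyl-5-(prop-1-en-2-yl)cyclohex-2-en-1-one, hydroxypropyl trans to isopropenyl | CC1=CC[C@@H](C(C)=C)[C@](C)(CCCO)C1=O | intermediate
9 | 3-[1,3-dimethyl-2-oxo-6-(prop-1-en-2-yl)cyclohex-3-en-1-yl]propanal, propanal chain trans to isopropenyl | CC1=CC[C@@H](C(C)=C)[C@](C)(CCC=O)C1=O | intermediate (key-step precursor)
10 | 3β-hydroxy-11-nordrim-7-en-9-one (5α-H, 10β-CH3) | O=C1[C@@]2(C)CC[C@H](O)C(C)(C)[C@@H]2CC=C1C | intermediate (key-step product)
11 | 3β-(tert-butyldimethylsilyloxy)-11-nordrim-7-en-9-one | O=C1[C@@]2(C)CC[C@H](O[Si](C)(C)C(C)(C)C)C(C)(C)[C@@H]2CC=C1C | intermediate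
12 | lithium 3β-(tert-butyldimethylsilyloxy)-11-nordrim-8-en-9-olate | [Li]OC=1[C@@]2(C)CC[C@H](O[Si](C)(C)C(C)(C)C)C(C)(C)[C@@H]2CCC=1C | intermediate (not isolated)
13 | 3β-(tert-butyldimethylsilyloxy)-11-nordrim-8-en-9-yl trifluoromethanesulfonate | O=S(=O)(OC=1[C@@]2(C)CC[C@H](O[Si](C)(C)C(C)(C)C)C(C)(C)[C@@H]2CCC=1C)C(F)(F)F | intermediate
14 | methyl 3β-(tert-butyldimethylsilyloxy)drim-8-en-11-oate | COC(=O)C=1[C@@]2(C)CC[C@H](O[Si](C)(C)C(C)(C)C)C(C)(C)[C@@H]2CCC=1C | intermediate
15 | methyl 8α,9α-epoxy-3β-(tert-butyldimethylsilyloxy)driman-11-oate | COC(=O)[C@]1(O3)[C@@]2(C)CC[C@H](O[Si](C)(C)C(C)(C)C)C(C)(C)[C@@H]2CC[C@]13C | intermediate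
16 | methyl 3β-(tert-butyldimethylsilyloxy)-8α-hydroxydriman-11-oate (9α-H) | COC(=O)[C@@H]1[C@@]2(C)CC[C@H](O[Si](C)(C)C(C)(C)C)C(C)(C)[C@@H]2CC[C@@]1(C)O | intermediate
17 | 3β-(tert-butyldimethylsilyloxy)drimane-8α,11-diol | OC[C@@H]1[C@@]2(C)CC[C@H](O[Si](C)(C)C(C)(C)C)C(C)(C)[C@@H]2CC[C@@]1(C)O | intermediate
18 | 3β-(tert-butyldimethylsilyloxy)-11-(phenylsulfanyl)driman-8α-ol | c3ccccc3SC[C@@H]1[C@@]2(C)CC[C@H](O[Si](C)(C)C(C)(C)C)C(C)(C)[C@@H]2CC[C@@]1(C)O | intermediate
19 | 3β-(tert-butyldimethylsilyloxy)-11-(phenylsulfonyl)driman-8α-ol | O=S(=O)(c3ccccc3)C[C@@H]1[C@@]2(C)CC[C@H](O[Si](C)(C)C(C)(C)C)C(C)(C)[C@@H]2CC[C@@]1(C)O | intermediate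
20 | (2E,6E)-farnesyl bromide | CC(C)=CCC/C(C)=C/CC/C(C)=C/CBr | starting material
21 | C11,O8-dilithio derivative of 19 | [Li]C(S(=O)(=O)c3ccccc3)[C@@H]1[C@@]2(C)CC[C@H](O[Si](C)(C)C(C)(C)C)C(C)(C)[C@@H]2CC[C@@]1(C)O[Li] | intermediate (not isolated)
22 | 3β-(tert-butyldimethylsilyloxy)-11-(phenylsulfonyl)polypoda-13E,17E,21-trien-8α-ol, C11 epimer mixture | CC(C)=CCC/C(C)=C/CC/C(C)=C/CC(S(=O)(=O)c3ccccc3)[C@@H]1[C@@]2(C)CC[C@H](O[Si](C)(C)C(C)(C)C)C(C)(C)[C@@H]2CC[C@@]1(C)O | intermediate
23 | 3β-(tert-butyldimethylsilyloxy)polypoda-13E,17E,21-trien-8α-ol | CC(C)=CCC/C(C)=C/CC/C(C)=C/CC[C@@H]1[C@@]2(C)CC[C@H](O[Si](C)(C)C(C)(C)C)C(C)(C)[C@@H]2CC[C@@]1(C)O | intermediate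
24 | (8R)-polypoda-13E,17E,21-triene-3β,8α-diol (CID57401582) | CC(C)=CCC/C(C)=C/CC/C(C)=C/CC[C@@H]1[C@@]2(C)CC[C@H](O)C(C)(C)[C@@H]2CC[C@@]1(C)O | target

**Totals**

Total step count: 16. Longest linear sequence: 16 steps, from 1 to 24 (4 and 20 are commercial).

**Steps most likely to fail**

Step 5. The C4 radical may be reduced to an isopropyl group before it closes, the alkoxy radical may reopen faster than it is quenched, or the two faces of the aldehyde may be poorly differentiated. Any of these would give ring A in low yield or as a C3 epimer mixture. The fallback moves the acceptor to a nitrile and sets C3 by a separate hydride reduction. It sets out from 9, which is converted in one operation (aqueous NH3, I2, THF) into the nitrile 3-[1,3-dimethyl-2-oxo-6-(prop-1-en-2-yl)cyclohex-3-en-1-yl]propanenitrile F1. Under the same iron hydride conditions, for which nitrile acceptors are established, the C4 radical should add to the nitrile carbon to give the cyclic imine 3-imino-11-nordrim-7-en-9-one F2. Acidic work-up hydrolyses this to 11-nordrim-7-ene-3,9-dione F3. NaBH4 in MeOH/CH2Cl2 at −78 °C should then reduce the saturated 4,4-dimethyl C3 ketone by axial hydride delivery to the equatorial 3β-alcohol and leave the hindered conjugated C9 ketone, which comes back to the route at 10.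

Step 14. C-alkylation may be slow because the C11 carbanion is crowded by C8 and C10, so that dehydrobromination of 20 by the basic dianion or O-alkylation of the C8 alkoxide takes over. The fallback reverses the polarity of the C11–C12 bond formation. It sets out from 17, whose primary hydroxyl is converted (PPh3, I2, imidazole, toluene, 60 °C) into 3β-(tert-butyldimethylsilyloxy)-11-iododriman-8α-ol F4. Separately, 20 and PhSO2Na (DMF, rt) give (2E,6E)-farnesyl phenyl sulfone F5, which n-BuLi (THF/DMPU, −78 °C) turns into its α-lithio derivative F6. An excess of this unhindered allylic carbanion should take up the hydroxyl proton and displace iodide from F4 to give 3β-(tert-butyldimethylsilyloxy)-12-(phenylsulfonyl)polypoda-13E,17E,21-trien-8α-ol F7. The allylic sulfonyl group is then removed with LiBHEt3 and catalytic PdCl2(dppp) in THF at 0 °C, a method that keeps the position and E geometry of the C13 alkene, and the route is rejoined at 23.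

Step 3. The borane may also add to the isopropenyl group or reduce the enone carbonyl, and the peroxide stage may epoxidise the enone C=C. The fallback replaces hydroboration and alcohol oxidation by one palladium-catalysed oxidation. It sets out from 6 and applies the aldehyde-selective (anti-Markovnikov) Wacker oxidation (PdCl2(PhCN)2, CuCl2, AgNO2, O2, t-BuOH/MeNO2, rt). Only the monosubstituted allyl alkene should react under these conditions, which comes back to the route directly at 9. This fallback makes no new compound (F0).

**Further compounds**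

F1 | step 5 | 3-[1,3-dimethyl-2-oxo-6-(prop-1-en-2-yl)cyclohex-3-en-1-yl]propanenitrile, nitrile chain trans to isopropenyl | CC1=CC[C@@H](C(C)=C)[C@](C)(CCC#N)C1=O
F2 | step 5 | 3-imino-11-nordrim-7-en-9-one | O=C1[C@@]2(C)CCC(=N)C(C)(C)[C@@H]2CC=C1C
F3 | step 5 | 11-nordrim-7-ene-3,9-dione | O=C1[C@@]2(C)CCC(=O)C(C)(C)[C@@H]2CC=C1C
F4 | step 14 | 3β-(tert-butyldimethylsilyloxy)-11-iododriman-8α-ol | IC[C@@H]1[C@@]2(C)CC[C@H](O[Si](C)(C)C(C)(C)C)C(C)(C)[C@@H]2CC[C@@]1(C)O
F5 | step 14 | (2E,6E)-farnesyl phenyl sulfone | CC(C)=CCC/C(C)=C/CC/C(C)=C/CS(=O)(=O)c1ccccc1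
F6 | step 14 | α-lithio (2E,6E)-farnesyl phenyl sulfone | CC(C)=CCC/C(C)=C/CC/C(C)=C/C([Li])S(=O)(=O)c1ccccc1
F7 | step 14 | 3β-(tert-butyldimethylsilyloxy)-12-(phenylsulfonyl)polypoda-13E,17E,21-trien-8α-ol, C12 epimer mixture | CC(C)=CCC/C(C)=C/CC/C(C)=C/C(S(=O)(=O)c3ccccc3)C[C@@H]1[C@@]2(C)CC[C@H](O[Si](C)(C)C(C)(C)C)C(C)(C)[C@@H]2CC[C@@]1(C)O
F0 | step 3 | none | none
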